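**Retrosynthetic overview**
1. Target ⇒ global desilylation and Steglich ester at O8: acid 21 + decalin core 30.
2. Ring B (closed last) ⇒ intramolecular aldol C5–C6: the C4-ketone enolate, released from an enol silane, adds to the C6 aldehyde of 25 under thermodynamic control (sets C5 and C6).
3. C7–C8 ⇒ auxiliary-controlled syn-aldol of ring-A aldehyde 9 with the itaconate-derived N-acyl thiazolidinethione 17 (brings C6, C7, C11–C13).
4. Ring A is kept intact from 2-methylcyclohex-2-enone: CBS reduction (C1), allylic oxidation (C4=O), anti vinyl-cuprate addition (C10), vinyl → CH2CHO.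
5. Ring order: A is the purchased carbocycle, B closes in step 19; three branches (9, 17, 21) meet at steps 16 and 22.

Assumption/notation: eudesmane locants are used for the decalin (C1 = CH–O next to quaternary C10; C4 = ketone; C5 = ring-fusion CH; C6/C7/C8 = CH(OH)/CH(acrylate)/CH(O-acyl); C9 = CH2; C11–C13 = acrylate); the SMILES then reads as 1β-OH, 5α-H, 6α-OH, 7α-H, 8α-O-acyl, 10β-Me = (1R,5S,6S,7S,8S,10R).

**Ring-A aldehyde (steps 1–7)**

Step 1
Reactants: 1 2-methylcyclohex-2-en-1-one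
Product: 2 (R)-2-methylcyclohex-2-en-1-ol
Conditions: (S)-Me-CBS (10 mol %), catecholborane, toluene, −78 °C; aq. NaOH work-up
Reagents that add atoms: none
Why: Corey–Bakshi–Shibata reduction in which the α-methyl-alkenyl arm acts as the large group, so the (S)-catalyst delivers hydride to give the (R)-carbinol (future C1).

Step 2
Reactants: 2 (R)-2-methylcyclohex-2-en-1-ol
Product: 3 (R)-tert-butyldimethyl[(2-methylcyclohex-2-en-1-yl)oxy]silane
Conditions: TBSCl, imidazole, DMF, rt
Reagents that add atoms: tert-butyldimethylsilyl chloride CC(C)(C)[Si](C)(C)Cl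
Why: Standard silylation of a secondary allylic alcohol; the stereocentre is untouched.

Step 3
Reactants: 3 (R)-tert-butyldimethyl[(2-methylcyclohex-2-en-1-yl)oxy]silane
Product: 4 (R)-4-(tert-butyldimethylsilyloxy)-3-methylcyclohex-2-en-1-one
Conditions: Rh2(cap)4 (1 mol %), t-BuOOH (5 equiv), K2CO3, CH2Cl2, rt
Reagents that add atoms: tert-butyl hydroperoxide CC(C)(C)OO
Why: Doyle-type catalytic allylic C–H oxidation at the only allylic methylene gives the γ-silyloxy enone (future C4=O) without touching the carbinol centre.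

Step 4
Reactants: 4 (R)-4-(tert-butyldimethylsilyloxy)-3-methylcyclohex-2-en-1-one
Product: 5 (3R,4R)-4-(tert-butyldimethylsilyloxy)-3-methyl-1-(trimethylsilyloxy)-3-vinylcyclohex-1-ene
Conditions: CH2=CHMgBr, CuBr·SMe2 (20 mol %), TMSCl, HMPA, THF, −78 → −40 °C; Et3N, pentane, filtration
Reagents that add atoms: vinylmagnesium bromide C=C[Mg]Br; chlorotrimethylsilane C[Si](C)(C)Cl
Why: Cu-catalysed, TMSCl-accelerated conjugate addition (Kuwajima–Nakamura) in which vinyl adds anti to the pseudo-axial γ-OTBS group, setting the quaternary C10 (methyl cis to OTBS) and trapping the C4/C5 enolate regiospecifically.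

Step 5
Reactants: 5 (3R,4R)-4-(tert-butyldimethylsilyloxy)-3-methyl-1-(trimethylsilyloxy)-3-vinylcyclohex-1-ene
Product: 7 (3R,4R)-1,4-bis(tert-butyldimethylsilyloxy)-3-methyl-3-vinylcyclohex-1-ene, via lithium enolate 6 (not isolated)
Conditions: MeLi, THF, 0 °C → rt; then TBSOTf, −78 °C
Reagents that add atoms: tert-butyldimethylsilyl triflate CC(C)(C)[Si](C)(C)OS(=O)(=O)C(F)(F)F
Why: Stork–House cleavage of the TMS enol ether gives the regiodefined lithium enolate, whose O-silylation yields a robust TBS enol ether that masks the ketone and stores the C5 nucleophile.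

Step 6
Reactants: 7 (3R,4R)-1,4-bis(tert-butyldimethylsilyloxy)-3-methyl-3-vinylcyclohex-1-ene
Product: 8 2-[(1R,6R)-3,6-bis(tert-butyldimethylsilyloxy)-1-methylcyclohex-2-en-1-yl]ethan-1-ol
Conditions: 9-BBN, THF, 0 °C → rt; then NaBO3·4H2O, H2O, rt
Reagents that add atoms: sodium perborate [Na+].[Na+].O[B-]1(O)OO[B-](O)(O)OO1
Why: Anti-Markovnikov hydroboration–oxidation in which 9-BBN selects the monosubstituted vinyl group over the hindered trisubstituted enol ether, and perborate oxidises under mild conditions.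

Step 7
Reactants: 8 2-[(1R,6R)-3,6-bis(tert-butyldimethylsilyloxy)-1-methylcyclohex-2-en-1-yl]ethan-1-ol
Product: 9 2-[(1R,6R)-3,6-bis(tert-butyldimethylsilyloxy)-1-methylcyclohex-2-en-1-yl]acetaldehyde
Conditions: SO3·pyridine, DMSO, i-Pr2NEt, CH2Cl2, 0 °C
Reagents that add atoms: none
Why: Parikh–Doering oxidation is non-acidic, so the enol silane survives and the C8 aldehyde is obtained without over-oxidation.

**Aldol donor (steps 8–12)**

Step 8
Reactants: 10 D-phenylalanine
Product: 11 (R)-2-amino-3-phenylpropan-1-ol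
Conditions: LiAlH4, THF, reflux; Fieser work-up
Reagents that add atoms: none
Why: Hydride reduction of the amino acid to the amino alcohol does not involve the stereocentre.

Step 9
Reactants: 11 (R)-2-amino-3-phenylpropan-1-ol
Product: 12 (R)-4-benzyl-1,3-thiazolidine-2-thione
Conditions: CS2 (excess), aq. KOH, reflux
Reagents that add atoms: carbon disulfide S=C=S
Why: Dithiocarbamate formation and intramolecular S-alkylation at the primary carbon (via the O-xanthate) give the Crimmins auxiliary with the N-bearing stereocentre unchanged.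

Step 10
Reactants: 13 itaconic acid
Product: 14 itaconic anhydride
Conditions: AcCl, reflux
Reagents that add atoms: none
Why: Cyclodehydration of the 1,4-diacid to the five-membered anhydride, stopped before isomerisation to citraconic anhydride.

Step 11
Reactants: 12 (R)-4-benzyl-1,3-thiazolidine-2-thione; 14 itaconic anhydride
Product: 16 4-[(R)-4-benzyl-2-thioxo-1,3-thiazolidin-3-yl]-2-methylidene-4-oxobutanoic acid, via lithium thiazolidinethionide 15 (not isolated)
Conditions: n-BuLi, THF, −78 °C; then 14, −78 °C; AcOH quench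
Reagents that add atoms: none
Why: N-acylation by anhydride ring-opening at the more electrophilic non-conjugated carbonyl (the same regiochemistry as alcoholysis of itaconic anhydride) puts the auxiliary on C6 and leaves the conjugated C12 acid free.

Step 12
Reactants: 16 4-[(R)-4-benzyl-2-thioxo-1,3-thiazolidin-3-yl]-2-methylidene-4-oxobutanoic acid
Product: 17 methyl 4-[(R)-4-benzyl-2-thioxo-1,3-thiazolidin-3-yl]-2-methylidene-4-oxobutanoate
Conditions: TMSCHN2, toluene/MeOH, 0 °C
Reagents that add atoms: (trimethylsilyl)diazomethane C[Si](C)(C)C=[N+]=[N-]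
Why: Base-free methyl esterification avoids isomerisation of the itaconyl unit to the mesaconyl isomer.

**Acyl side chain (steps 13–15)**

Step 13
Reactants: 18 methyl acrylate
Product: 19 methyl 2-(hydroxymethyl)acrylate
Conditions: aq. HCHO (37 %), DABCO, dioxane/H2O, rt
Reagents that add atoms: formaldehyde C=O
Why: Morita–Baylis–Hillman reaction of the acrylate with formaldehyde.

Step 14
Reactants: 19 methyl 2-(hydroxymethyl)acrylate
Product: 20 methyl 2-[(tert-butyldimethylsilyloxy)methyl]acrylate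
Conditions: TBSCl, imidazole, DMF, 0 °C → rt
Reagents that add atoms: tert-butyldimethylsilyl chloride CC(C)(C)[Si](C)(C)Cl
Why: Silylation of the primary allylic alcohol.

Step 15
Reactants: 20 methyl 2-[(tert-butyldimethylsilyloxy)methyl]acrylate
Product: 21 2-[(tert-butyldimethylsilyloxy)methyl]acrylic acid
Conditions: LiOH, THF/H2O, 0 °C; then 1 M HCl to pH 3
Reagents that add atoms: lithium hydroxide [Li+].[OH-]
Why: Saponification of the methyl ester, with the primary TBS ether stable to cold aqueous base and brief mild acidification.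

**Union, ring closure and end game (steps 16–23)**

Step 16
Reactants: 17 methyl 4-[(R)-4-benzyl-2-thioxo-1,3-thiazolidin-3-yl]-2-methylidene-4-oxobutanoate; 9 2-[(1R,6R)-3,6-bis(tert-butyldimethylsilyloxy)-1-methylcyclohex-2-en-1-yl]acetaldehyde
Product: 23 methyl (3R,4S)-3-{[(R)-4-benzyl-2-thioxo-1,3-thiazolidin-3-yl]carbonyl}-5-[(1R,6R)-3,6-bis(tert-butyldimethylsilyloxy)-1-methylcyclohex-2-en-1-yl]-4-hydroxy-2-methylidenepentanoate, via titanium enolate 22 (not isolated)
Conditions: 17, TiCl4 (1.05 equiv), CH2Cl2, 0 °C; i-Pr2NEt (1.1 equiv), NMP (1 equiv), −78 °C; then 9, −78 °C; aq. NH4Cl at −78 °C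
Reagents that add atoms: none
Why: Crimmins titanium aldol in the Evans-syn mode, where the (Z)-enolate reacts at its α-carbon through a Zimmerman–Traxler chair and the (R)-auxiliary fixes the face, giving the 7,8-syn adduct with the target configuration at C7 and C8 (7R,8S here) irrespective of the remote C10.

Step 17
Reactants: 23 aldol adduct (name as in step 16)
Product: 24 methyl (3R,4S)-3-{[(R)-4-benzyl-2-thioxo-1,3-thiazolidin-3-yl]carbonyl}-5-[(1R,6R)-3,6-bis(tert-butyldimethylsilyloxy)-1-methylcyclohex-2-en-1-yl]-2-methylidene-4-(triethylsilyloxy)pentanoate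
Conditions: TESOTf, 2,6-lutidine, CH2Cl2, −78 °C
Reagents that add atoms: triethylsilyl triflate CC[Si](CC)(CC)OS(=O)(=O)C(F)(F)F
Why: Immediate silylation of O8 blocks retro-aldol and lactonisation onto the C12 ester, and gives a group removable later in the presence of TBS ethers.

Step 18
Reactants: 24 TES-protected aldol adduct (name as in step 17)
Product: 25 methyl (3R,4S)-5-[(1R,6R)-3,6-bis(tert-butyldimethylsilyloxy)-1-methylcyclohex-2-en-1-yl]-3-formyl-2-methylidene-4-(triethylsilyloxy)pentanoate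
Conditions: DIBAL-H (1.3 equiv), CH2Cl2, −78 °C, 10 min; Rochelle salt
Reagents that add atoms: none
Why: The highly electrophilic N-acyl thiazolidinethione is reduced to a stable aluminium hemiaminal that releases the C6 aldehyde on work-up, faster than the conjugated methyl ester reacts, while the ketone stays masked as the enol silane.

Step 19
Reactants: 25 aldehyde (name as in step 18)
Product: 28 methyl 1β-(tert-butyldimethylsilyloxy)-6α-hydroxy-4-oxo-8α-(triethylsilyloxy)-15-nor-5α-eudesm-11(13)-en-12-oate, via keto-aldehyde 26 (not isolated), via lithium carboxylate 27 (not isolated)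
Conditions: TBAF (1.05 equiv), THF, −78 °C; then aq. LiOH, THF/H2O, 0 °C → rt; CO2, evaporate; MeI, DMF, rt
Reagents that add atoms: iodomethane CI; lithium hydroxide [Li+].[OH-]
Why: Fluoride unmasks the C4 ketone as its C5 enolate, which closes ring B by intramolecular aldol addition to the C6 aldehyde; hydroxide then equilibrates C5 and C6 (enolisation, retro-aldol/aldol) to the all-equatorial, hydrogen-bonded trans-decalin (5α-H, 6α-OH; only the angular methyl axial) and funnels ester or any 6,12-lactone to carboxylate 27, which MeI re-esterifies without acid.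

Step 20
Reactants: 28 decalin hydroxy ester (name as in step 19)
Product: 29 methyl 1β,6α-bis(tert-butyldimethylsilyloxy)-4-oxo-8α-(triethylsilyloxy)-15-nor-5α-eudesm-11(13)-en-12-oate
Conditions: TBSOTf, 2,6-lutidine, CH2Cl2, −40 → 0 °C
Reagents that add atoms: tert-butyldimethylsilyl triflate CC(C)(C)[Si](C)(C)OS(=O)(=O)C(F)(F)F
Why: Silylation of the hindered 6-OH prevents 6,12-lactonisation and leaves O8 as the only hydroxyl to be freed next.

Step 21
Reactants: 29 tris-silyl ether (name as in step 20)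
Product: 30 methyl 1β,6α-bis(tert-butyldimethylsilyloxy)-8α-hydroxy-4-oxo-15-nor-5α-eudesm-11(13)-en-12-oate
Conditions: HF·pyridine, pyridine, THF, 0 °C
Reagents that add atoms: none
Why: Buffered HF cleaves the secondary TES ether far faster than the two hindered secondary TBS ethers, freeing only the 8-OH.

Step 22
Reactants: 30 8-hydroxy ester (name as in step 21); 21 2-[(tert-butyldimethylsilyloxy)methyl]acrylic acid
Product: 31 methyl 1β,6α-bis(tert-butyldimethylsilyloxy)-8α-{2-[(tert-butyldimethylsilyloxy)methyl]acryloyloxy}-4-oxo-15-nor-5α-eudesm-11(13)-en-12-oate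
Conditions: DCC, DMAP (cat.), CH2Cl2, 0 °C → rt
Reagents that add atoms: none
Why: Steglich esterification of the only free hydroxyl with retention at C8, the acylation outrunning 8,12-lactonisation.

Step 23
Reactants: 31 fully protected diester (name as in step 22)
Product: 32 methyl 1β,6α-dihydroxy-8α-[2-(hydroxymethyl)acryloyloxy]-4-oxo-15-nor-5α-eudesm-11(13)-en-12-oate (target, CNP0144895.1)
Conditions: HF·pyridine (excess), pyridine, THF, 0 °C → rt
Reagents that add atoms: none
Why: Buffered fluoride removes the three TBS ethers under near-neutral conditions, which spare both acrylates, the β-hydroxy ketone and the lactonisation-prone γ-hydroxy ester.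

**Compound list**

1 | 2-methylcyclohex-2-en-1-one | CC1=CCCCC1=O | starting material
2 | (R)-2-methylcyclohex-2-en-1-ol | CC1=CCCC[C@H]1O | intermediate
3 | (R)-tert-butyldimethyl[(2-methylcyclohex-2-en-1-yl)oxy]silane | CC1=CCCC[C@H]1O[Si](C)(C)C(C)(C)C | intermediate
4 | (R)-4-(tert-butyldimethylsilyloxy)-3-methylcyclohex-2-en-1-one | O=C1C=C(C)[C@H](O[Si](C)(C)C(C)(C)C)CC1 | intermediate
5 | (3R,4R)-4-(TBSO)-3-methyl-1-(TMSO)-3-vinylcyclohex-1-ene (vinyl trans to OTBS) | C=C[C@@]1(C)[C@H](O[Si](C)(C)C(C)(C)C)CCC(O[Si](C)(C)C)=C1 | intermediate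
6 | lithium (3R,4R)-4-(TBSO)-3-methyl-3-vinylcyclohex-1-en-1-olate | C=C[C@@]1(C)[C@H](O[Si](C)(C)C(C)(C)C)CCC([O-])=C1.[Li+] | intermediate (not isolated)
7 | (3R,4R)-1,4-bis(TBSO)-3-methyl-3-vinylcyclohex-1-ene | C=C[C@@]1(C)[C@H](O[Si](C)(C)C(C)(C)C)CCC(O[Si](C)(C)C(C)(C)C)=C1 | intermediate
8 | 2-[(1R,6R)-3,6-bis(TBSO)-1-methylcyclohex-2-en-1-yl]ethan-1-ol | OCC[C@@]1(C)[C@H](O[Si](C)(C)C(C)(C)C)CCC(O[Si](C)(C)C(C)(C)C)=C1 | intermediate
9 | 2-[(1R,6R)-3,6-bis(TBSO)-1-methylcyclohex-2-en-1-yl]acetaldehyde | O=CC[C@@]1(C)[C@H](O[Si](C)(C)C(C)(C)C)CCC(O[Si](C)(C)C(C)(C)C)=C1 | intermediate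
10 | D-phenylalanine | N[C@H](Cc1ccccc1)C(=O)O | starting material
11 | (R)-2-amino-3-phenylpropan-1-ol | N[C@H](Cc1ccccc1)CO | intermediate
12 | (R)-4-benzyl-1,3-thiazolidine-2-thione | S=C1N[C@H](Cc2ccccc2)CS1 | intermediate
13 | itaconic acid | C=C(CC(=O)O)C(=O)O | starting material
14 | itaconic anhydride | C=C1CC(=O)OC1=O | intermediate
15 | lithium (R)-4-benzyl-2-thioxo-1,3-thiazolidin-3-ide | S=C1[N-][C@H](Cc2ccccc2)CS1.[Li+] | intermediate (not isolated)
16 | 4-[(R)-4-benzyl-2-thioxo-1,3-thiazolidin-3-yl]-2-methylidene-4-oxobutanoic acid | C=C(CC(=O)N1[C@H](Cc2ccccc2)CSC1=S)C(=O)O | intermediate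
17 | methyl 4-[(R)-4-benzyl-2-thioxo-1,3-thiazolidin-3-yl]-2-methylidene-4-oxobutanoate | C=C(CC(=O)N1[C@H](Cc2ccccc2)CSC1=S)C(=O)OC | intermediate
18 | methyl acrylate | C=CC(=O)OC | starting material
19 | methyl 2-(hydroxymethyl)acrylate | C=C(CO)C(=O)OC | intermediate
20 | methyl 2-[(tert-butyldimethylsilyloxy)methyl]acrylate | C=C(CO[Si](C)(C)C(C)(C)C)C(=O)OC | intermediate
21 | 2-[(tert-butyldimethylsilyloxy)methyl]acrylic acid | C=C(CO[Si](C)(C)C(C)(C)C)C(=O)O | intermediate
22 | (Z)-trichlorotitanium enolate of 17 | C=C(C(=O)OC)/C=C(\O[Ti](Cl)(Cl)Cl)N1[C@H](Cc2ccccc2)CSC1=S | intermediate (not isolated)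
23 | syn-aldol adduct, (3R,4S)-4-hydroxy imide (name in step 16) | C=C(C(=O)OC)[C@@H](C(=O)N1[C@H](Cc2ccccc2)CSC1=S)[C@@H](O)C[C@@]3(C)[C@H](O[Si](C)(C)C(C)(C)C)CCC(O[Si](C)(C)C(C)(C)C)=C3 | intermediate
24 | 4-O-TES ether of 23 (name in step 17) | C=C(C(=O)OC)[C@@H](C(=O)N1[C@H](Cc2ccccc2)CSC1=S)[C@@H](O[Si](CC)(CC)CC)C[C@@]3(C)[C@H](O[Si](C)(C)C(C)(C)C)CCC(O[Si](C)(C)C(C)(C)C)=C3 | intermediate
25 | methyl (3R,4S)-5-[(1R,6R)-3,6-bis(TBSO)-1-methylcyclohex-2-en-1-yl]-3-formyl-2-methylidene-4-(triethylsilyloxy)pentanoate | C=C(C(=O)OC)[C@@H](C=O)[C@@H](O[Si](CC)(CC)CC)C[C@@]1(C)[C@H](O[Si](C)(C)C(C)(C)C)CCC(O[Si](C)(C)C(C)(C)C)=C1 | intermediate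
26 | methyl (3R,4S)-5-[(1R,2R)-2-(TBSO)-1-methyl-5-oxocyclohexyl]-3-formyl-2-methylidene-4-(triethylsilyloxy)pentanoate | C=C(C(=O)OC)[C@@H](C=O)[C@@H](O[Si](CC)(CC)CC)C[C@@]1(C)[C@H](O[Si](C)(C)C(C)(C)C)CCC(=O)C1 | intermediate (not isolated)
27 | lithium 1β-(TBSO)-6α-hydroxy-4-oxo-8α-(TESO)-15-nor-5α-eudesm-11(13)-en-12-oate | CC[Si](CC)(CC)O[C@H]1C[C@@]2(C)[C@H](O[Si](C)(C)C(C)(C)C)CCC(=O)[C@@H]2[C@@H](O)[C@@H]1C(=C)C(=O)[O-].[Li+] | intermediate (not isolated)
28 | methyl 1β-(TBSO)-6α-hydroxy-4-oxo-8α-(TESO)-15-nor-5α-eudesm-11(13)-en-12-oate | CC[Si](CC)(CC)O[C@H]1C[C@@]2(C)[C@H](O[Si](C)(C)C(C)(C)C)CCC(=O)[C@@H]2[C@@H](O)[C@@H]1C(=C)C(=O)OC | intermediate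
29 | methyl 1β,6α-bis(TBSO)-4-oxo-8α-(TESO)-15-nor-5α-eudesm-11(13)-en-12-oate | CC[Si](CC)(CC)O[C@H]1C[C@@]2(C)[C@H](O[Si](C)(C)C(C)(C)C)CCC(=O)[C@@H]2[C@@H](O[Si](C)(C)C(C)(C)C)[C@@H]1C(=C)C(=O)OC | intermediate
30 | methyl 1β,6α-bis(TBSO)-8α-hydroxy-4-oxo-15-nor-5α-eudesm-11(13)-en-12-oate | O[C@H]1C[C@@]2(C)[C@H](O[Si](C)(C)C(C)(C)C)CCC(=O)[C@@H]2[C@@H](O[Si](C)(C)C(C)(C)C)[C@@H]1C(=C)C(=O)OC | intermediate
31 | methyl 1β,6α-bis(TBSO)-8α-{2-[(TBSO)methyl]acryloyloxy}-4-oxo-15-nor-5α-eudesm-11(13)-en-12-oate | C=C(CO[Si](C)(C)C(C)(C)C)C(=O)O[C@H]1C[C@@]2(C)[C@H](O[Si](C)(C)C(C)(C)C)CCC(=O)[C@@H]2[C@@H](O[Si](C)(C)C(C)(C)C)[C@@H]1C(=C)C(=O)OC | intermediate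
32 | methyl 1β,6α-dihydroxy-8α-[2-(hydroxymethyl)acryloyloxy]-4-oxo-15-nor-5α-eudesm-11(13)-en-12-oate | C=C(CO)C(=O)O[C@H]1C[C@@]2(C)[C@H](O)CCC(=O)[C@@H]2[C@@H](O)[C@@H]1C(=C)C(=O)OC | target

**Step count**
Total: 23 steps. Longest linear sequence: 15 steps (1–7, then 16–23), i.e. 65 % of the total.

**Three steps most likely to fail, with fallbacks**

Step 16 (titanium aldol of 17). Dienolate 22 carries its own acrylate, so self-Michael addition, γ-attack or lactonisation of the adduct onto the C12 ester can erode yield and selectivity. The fallback sets out from 9 (with auxiliary 12) and carries C11 as a vinyl bromide, adding C12 late by carbonylation. Auxiliary 12 is acylated with purchased 3-bromobut-3-enoic acid (DCC, cat. DMAP) to give the N-(3-bromobut-3-enoyl)thiazolidinethione F1. The same TiCl4/i-Pr2NEt/NMP syn-aldol with 9 gives the bromovinyl aldol adduct F2, and TESOTf gives its TES ether F3. DIBAL-H, with no ester present, gives the bromovinyl aldehyde F4. TBAF then LiOH closes ring B to the bromovinyl decalin hydroxy ketone F5, and TBSOTf gives the 6-O-TBS ether F6. Pd-catalysed methoxycarbonylation (Pd(PPh3)4, CO 1 atm, MeOH, Et3N, DMF, 60 °C) then comes back to the route at 29.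

Step 18 (DIBAL-H on 24). The reduction must stop at the aldehyde and spare the methyl acrylate ester, and the β-silyloxy aldehyde 25 is prone to elimination. The fallback sets out from 24 and replaces the partial reduction by a redox pair: NaBH4 (THF/EtOH, 0 °C) cleaves only the thioimide to the primary alcohol F7, and Dess–Martin periodinane/pyridine oxidises it, coming back at 25.

Step 19 (cascade ring closure). Possible failures are E1cB loss of the 8-OTES group from the open aldehyde, dehydration of the aldol and incomplete re-esterification. The fallback sets out from 25 and closes the ring under Lewis-acid rather than basic conditions: BF3·OEt2 (CH2Cl2, −78 °C) triggers an intramolecular Mukaiyama aldol of the enol silane, which kinetically should give the cis-fused 5-epimer F8 with the ester intact. A separate equilibration (cat. DBU, toluene, 0 °C → rt) then epimerises C5 to the trans-fused isomer, coming back at 28.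

**Further compounds**

F1 | step 16 | (R)-1-(4-benzyl-2-thioxo-1,3-thiazolidin-3-yl)-3-bromobut-3-en-1-one | C=C(Br)CC(=O)N1[C@H](Cc2ccccc2)CSC1=S
F2 | step 16 | bromovinyl syn-aldol adduct (C11 = CBr=CH2 analogue of 23, no ester) | C=C(Br)[C@@H](C(=O)N1[C@H](Cc2ccccc2)CSC1=S)[C@@H](O)C[C@@]3(C)[C@H](O[Si](C)(C)C(C)(C)C)CCC(O[Si](C)(C)C(C)(C)C)=C3
F3 | step 16 | TES ether of F2 | C=C(Br)[C@@H](C(=O)N1[C@H](Cc2ccccc2)CSC1=S)[C@@H](O[Si](CC)(CC)CC)C[C@@]3(C)[C@H](O[Si](C)(C)C(C)(C)C)CCC(O[Si](C)(C)C(C)(C)C)=C3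
F4 | step 16 | bromovinyl aldehyde (CBr=CH2 analogue of 25) | C=C(Br)[C@@H](C=O)[C@@H](O[Si](CC)(CC)CC)C[C@@]1(C)[C@H](O[Si](C)(C)C(C)(C)C)CCC(O[Si](C)(C)C(C)(C)C)=C1
F5 | step 16 | 7β-(1-bromovinyl)-1β-(TBSO)-6α-hydroxy-8α-(TESO)-trans-decalin-4-one (eudesmane locants) | CC[Si](CC)(CC)O[C@H]1C[C@@]2(C)[C@H](O[Si](C)(C)C(C)(C)C)CCC(=O)[C@@H]2[C@@H](O)[C@@H]1C(Br)=C
F6 | step 16 | 6-O-TBS ether of F5 | CC[Si](CC)(CC)O[C@H]1C[C@@]2(C)[C@H](O[Si](C)(C)C(C)(C)C)CCC(=O)[C@@H]2[C@@H](O[Si](C)(C)C(C)(C)C)[C@@H]1C(Br)=C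
F7 | step 18 | methyl (3S,4S)-5-[(1R,6R)-3,6-bis(TBSO)-1-methylcyclohex-2-en-1-yl]-3-(hydroxymethyl)-2-methylidene-4-(triethylsilyloxy)pentanoate | C=C(C(=O)OC)[C@@H](CO)[C@@H](O[Si](CC)(CC)CC)C[C@@]1(C)[C@H](O[Si](C)(C)C(C)(C)C)CCC(O[Si](C)(C)C(C)(C)C)=C1
F8 | step 19 | 5-epi-28 (cis-fused, 5β-H) | CC[Si](CC)(CC)O[C@H]1C[C@@]2(C)[C@H](O[Si](C)(C)C(C)(C)C)CCC(=O)[C@H]2[C@@H](O)[C@@H]1C(=C)C(=O)OC
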